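## Retrosynthetic overview
1. Side chain: N-methylformamide ⇒ (S)-tortuosamine ⇒ methyl carbamate ⇒ (Curtius) propanoic acid ⇒ 2-cyanoethyl group.
2. C5 methylene ⇒ C5 ketone. The ketone is removed in the forward direction by reduction and radical deoxygenation, and it makes C6 an acidic α-aryl ketone carbon.
3. Key disconnection C6–CH2: 6-aryl-7,8-dihydroquinolin-5(6H)-one + acrylonitrile, by an enantioselective phase-transfer Michael addition that creates the only stereocentre.
4. C6–aryl bond: 7,8-dihydroquinolin-5(6H)-one + 4-bromoveratrole, by Pd-catalysed ketone α-arylation.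
5. Rings: none is formed in the route. The pyridine and the carbocycle are bought already fused, and the arene is bought.

Assumption: the facial sense of the Michael step is taken from the closest analogy (phase-transfer alkylation of 2-aryl-1-indanones) and is confirmed on the crystalline adduct by X-ray and chiral HPLC; the pseudoenantiomeric cinchoninium salt is the direct correction if the sense is reversed.

## Route

Step 1
Reactants: 1 7,8-dihydroquinolin-5(6H)-one; 2 4-bromo-1,2-dimethoxybenzene (4-bromoveratrole)
Product: 3 (±)-6-(3,4-dimethoxyphenyl)-7,8-dihydroquinolin-5(6H)-one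
Conditions: 1 (1.15 equiv), 2 (1.0 equiv), Pd(OAc)2 (2 mol %), XPhos (4 mol %), NaOtBu (1.5 equiv), toluene, 80 °C, Ar, 12 h
Reagents that add atoms: none
Why: Buchwald–Hartwig-type ketone α-arylation in which C6 is the only enolisable carbon of 1, the bulky biaryl phosphine keeps the pyridine nitrogen off zerovalent palladium and speeds reductive elimination, and the product rests as its hindered stabilised enolate so a second arylation is slow; the C6 centre is racemic here and is erased by enolisation in step 2.

Step 2
Reactants: 3 (±)-6-(3,4-dimethoxyphenyl)-7,8-dihydroquinolin-5(6H)-one; 4 acrylonitrile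
Product: 5 3-[(6S)-6-(3,4-dimethoxyphenyl)-5-oxo-5,6,7,8-tetrahydroquinolin-6-yl]propanenitrile
Conditions: 4 (2 equiv, added over 2 h), N-[4-(trifluoromethyl)benzyl]cinchonidinium bromide (10 mol %), 45% aq KOH (1 equiv), degassed toluene, −20 °C, Ar, 24 h; expected 80–90% ee, recrystallise from EtOH to ≥99% ee (chiral HPLC)
Reagents that add atoms: none
Why: Asymmetric phase-transfer Michael addition (cyanoethylation) in which the flat, geometry-fixed enolate of the acidic α-aryl ketone pairs tightly with the chiral ammonium ion (9-OH hydrogen bond to the enolate oxygen, quinoline over the pyridine-fused ring, electron-poor benzyl over the electron-rich dimethoxyphenyl ring), so acrylonitrile reaches only the open Si face of C6 and sets the (S) quaternary centre, the mirror of the Re-face delivery seen with the pseudoenantiomeric cinchoninium salt on 2-aryl-1-indanones.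

Step 3
Reactants: 5 3-[(6S)-6-(3,4-dimethoxyphenyl)-5-oxo-5,6,7,8-tetrahydroquinolin-6-yl]propanenitrile
Product: 6 3-[(6S)-6-(3,4-dimethoxyphenyl)-5-hydroxy-5,6,7,8-tetrahydroquinolin-6-yl]propanenitrile (both C5 epimers)
Conditions: NaBH4 (1.5 equiv), MeOH/THF 2:1, 0 °C to rt, 4 h
Reagents that add atoms: none
Why: Chemoselective borohydride 1,2-reduction of the non-enolisable aryl ketone leaves the nitrile, the pyridine and the quaternary centre untouched, and the new C5 carbinol centre may form as an epimer mixture because C5 becomes CH2 in step 5.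

Step 4
Reactants: 6 3-[(6S)-6-(3,4-dimethoxyphenyl)-5-hydroxy-5,6,7,8-tetrahydroquinolin-6-yl]propanenitrile (both C5 epimers)
Product: 7 O-[(6S)-6-(2-cyanoethyl)-6-(3,4-dimethoxyphenyl)-5,6,7,8-tetrahydroquinolin-5-yl] 1H-imidazole-1-carbothioate (both C5 epimers)
Conditions: 1,1'-thiocarbonyldiimidazole (2.5 equiv), DMAP (0.3 equiv), 1,2-dichloroethane, reflux, 16 h
Reagents that add atoms: 1,1'-thiocarbonyldiimidazole, S=C(n1ccnc1)n1ccnc1
Why: Neutral thioacylation (first half of the Barton–McCombie deoxygenation) avoids a free alkoxide that could add to the nitrile and avoids MeI that would quaternise the pyridine, and the product cannot undergo Chugaev elimination because C5 has no β-hydrogen.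

Step 5
Reactants: 7 O-[(6S)-6-(2-cyanoethyl)-6-(3,4-dimethoxyphenyl)-5,6,7,8-tetrahydroquinolin-5-yl] 1H-imidazole-1-carbothioate (both C5 epimers)
Product: 8 3-[(6R)-6-(3,4-dimethoxyphenyl)-5,6,7,8-tetrahydroquinolin-6-yl]propanenitrile
Conditions: Bu3SnH (2 equiv, 0.2 M), AIBN (0.2 equiv in portions), toluene, 90 °C, 3 h
Reagents that add atoms: none
Why: Barton–McCombie radical deoxygenation is chosen because a C5 cation beside the pyridine is disfavoured and would provoke a 1,2-shift of the electron-rich aryl group, whereas the pyridyl-stabilised secondary radical is quenched by concentrated Bu3SnH faster than neophyl-type aryl migration or its reversible addition to the nitrile; C6 is untouched and its descriptor changes to (R) only through the priority rules.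

Step 6
Reactants: 8 3-[(6R)-6-(3,4-dimethoxyphenyl)-5,6,7,8-tetrahydroquinolin-6-yl]propanenitrile
Product: 11 3-[(6R)-6-(3,4-dimethoxyphenyl)-5,6,7,8-tetrahydroquinolin-6-yl]propanoic acid, via primary amide 9 (not isolated), via sodium carboxylate 10 (not isolated)
Conditions: NaOH (6 equiv), EtOH/H2O 1:1, reflux, 24 h; then HCl to pH 5.5, extract with CHCl3/i-PrOH 3:1
Reagents that add atoms: water, O; sodium hydroxide NaOH, [Na+].[OH-]
Why: Alkaline hydrolysis of an unhindered primary nitrile is robust, and with the ketone gone there is no retro-Michael pathway, so the quaternary centre cannot be lost.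

Step 7
Reactants: 11 3-[(6R)-6-(3,4-dimethoxyphenyl)-5,6,7,8-tetrahydroquinolin-6-yl]propanoic acid
Product: 14 methyl N-{2-[(6S)-6-(3,4-dimethoxyphenyl)-5,6,7,8-tetrahydroquinolin-6-yl]ethyl}carbamate, via acyl azide 12 (not isolated), via isocyanate 13 (not isolated)
Conditions: DPPA (1.1 equiv), Et3N (1.2 equiv), toluene, 25 °C 1 h then 90 °C 2 h; MeOH (20 equiv), 65 °C, 6 h
Reagents that add atoms: diphenylphosphoryl azide, O=P(N=[N+]=[N-])(Oc1ccccc1)Oc1ccccc1; methanol, CO
Why: Curtius rearrangement in its one-pot DPPA form moves the primary CH2 from carbon to nitrogen under non-oxidising conditions that spare the electron-rich arene and the pyridine, gives the required two-carbon C6-to-N tether, and keeps the old carboxyl carbon as the carbamate carbonyl; the remote stereocentre is not involved.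

Step 8
Reactants: 14 methyl N-{2-[(6S)-6-(3,4-dimethoxyphenyl)-5,6,7,8-tetrahydroquinolin-6-yl]ethyl}carbamate
Product: 15 2-[(6S)-6-(3,4-dimethoxyphenyl)-5,6,7,8-tetrahydroquinolin-6-yl]-N-methylethan-1-amine ((S)-tortuosamine)
Conditions: LiAlH4 (4 equiv), THF, 0 °C to reflux, 4 h; Fieser work-up
Reagents that add atoms: none
Why: Exhaustive hydride reduction of the carbamate turns its carbonyl carbon into the N-methyl group with no risk of over-alkylation, while the alkylpyridine and the aryl methyl ethers are inert to LiAlH4 on this time scale.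

Step 9
Reactants: 15 2-[(6S)-6-(3,4-dimethoxyphenyl)-5,6,7,8-tetrahydroquinolin-6-yl]-N-methylethan-1-amine ((S)-tortuosamine)
Product: 16 N-{2-[(6S)-6-(3,4-dimethoxyphenyl)-5,6,7,8-tetrahydroquinolin-6-yl]ethyl}-N-methylformamide (N-formyltortuosamine)
Conditions: HCO2Et (solvent), reflux, 16 h
Reagents that add atoms: ethyl formate, CCOC=O
Why: N-formylation by aminolysis of ethyl formate is clean because the secondary amine is the only acylable site, and the product is obtained as a pair of formamide rotamers of one enantiomer.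

## Compound list
1 | 7,8-dihydroquinolin-5(6H)-one | O=C1CCCc2ncccc12 | starting material
2 | 4-bromo-1,2-dimethoxybenzene | COc1ccc(Br)cc1OC | starting material
3 | (±)-6-(3,4-dimethoxyphenyl)-7,8-dihydroquinolin-5(6H)-one | COc1ccc(C2CCc3ncccc3C2=O)cc1OC | intermediate
4 | acrylonitrile | C=CC#N | starting material
5 | 3-[(6S)-6-(3,4-dimethoxyphenyl)-5-oxo-5,6,7,8-tetrahydroquinolin-6-yl]propanenitrile | COc1ccc([C@@]2(CCC#N)CCc3ncccc3C2=O)cc1OC | intermediate
6 | 3-[(6S)-6-(3,4-dimethoxyphenyl)-5-hydroxy-5,6,7,8-tetrahydroquinolin-6-yl]propanenitrile, C5 epimer mixture | COc1ccc([C@@]2(CCC#N)CCc3ncccc3C2O)cc1OC | intermediate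
7 | O-[(6S)-6-(2-cyanoethyl)-6-(3,4-dimethoxyphenyl)-5,6,7,8-tetrahydroquinolin-5-yl] 1H-imidazole-1-carbothioate, C5 epimer mixture | COc1ccc([C@@]2(CCC#N)CCc3ncccc3C2OC(=S)n4ccnc4)cc1OC | intermediate
8 | 3-[(6R)-6-(3,4-dimethoxyphenyl)-5,6,7,8-tetrahydroquinolin-6-yl]propanenitrile | COc1ccc([C@@]2(CCC#N)CCc3ncccc3C2)cc1OC | intermediate
9 | 3-[(6R)-6-(3,4-dimethoxyphenyl)-5,6,7,8-tetrahydroquinolin-6-yl]propanamide (not isolated) | COc1ccc([C@@]2(CCC(N)=O)CCc3ncccc3C2)cc1OC | intermediate
10 | sodium 3-[(6R)-6-(3,4-dimethoxyphenyl)-5,6,7,8-tetrahydroquinolin-6-yl]propanoate (not isolated) | COc1ccc([C@@]2(CCC(=O)[O-])CCc3ncccc3C2)cc1OC.[Na+] | intermediate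
11 | 3-[(6R)-6-(3,4-dimethoxyphenyl)-5,6,7,8-tetrahydroquinolin-6-yl]propanoic acid | COc1ccc([C@@]2(CCC(=O)O)CCc3ncccc3C2)cc1OC | intermediate
12 | 3-[(6R)-6-(3,4-dimethoxyphenyl)-5,6,7,8-tetrahydroquinolin-6-yl]propanoyl azide (not isolated) | COc1ccc([C@@]2(CCC(=O)N=[N+]=[N-])CCc3ncccc3C2)cc1OC | intermediate
13 | (6S)-6-(3,4-dimethoxyphenyl)-6-(2-isocyanatoethyl)-5,6,7,8-tetrahydroquinoline (not isolated) | COc1ccc([C@@]2(CCN=C=O)CCc3ncccc3C2)cc1OC | intermediate
14 | methyl N-{2-[(6S)-6-(3,4-dimethoxyphenyl)-5,6,7,8-tetrahydroquinolin-6-yl]ethyl}carbamate | COc1ccc([C@@]2(CCNC(=O)OC)CCc3ncccc3C2)cc1OC | intermediate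
15 | 2-[(6S)-6-(3,4-dimethoxyphenyl)-5,6,7,8-tetrahydroquinolin-6-yl]-N-methylethan-1-amine, (S)-tortuosamine | COc1ccc([C@@]2(CCNC)CCc3ncccc3C2)cc1OC | intermediate
16 | N-{2-[(6S)-6-(3,4-dimethoxyphenyl)-5,6,7,8-tetrahydroquinolin-6-yl]ethyl}-N-methylformamide, N-formyltortuosamine | COc1ccc([C@@]2(CCN(C)C=O)CCc3ncccc3C2)cc1OC | target

## Count and risks
Total step count: 9. Longest linear sequence: 9 (from 1 to 16).

**Risk A, step 2.** The level and the sense of induction are unproven on this pyridine-fused substrate.
- The fallback sets out from 3 and comes back at 5. It gives up induction in favour of resolution with recycling.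
- 3 is cyanoethylated with 4 under achiral catalysis (benzyltrimethylammonium hydroxide, 10 mol %, t-BuOH/THF, 0 °C) to give the racemic keto nitrile F1.
- F1 is split by preparative chiral SFC (amylose tris(3,5-dimethylphenylcarbamate) phase, CO2/MeOH) into 5 and the (R)-keto nitrile F2.
- F2 is returned to 3 by base-induced retro-Michael cleavage (KOtBu, 1.5 equiv, t-BuOH, 80 °C). The cleavage is driven by formation of the stabilised enolate of 3, so little material is lost.

**Risk B, step 4.** The neopentyl, benzylic secondary alcohol may resist thioacylation, which would block the radical deoxygenation.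
- The fallback sets out from 5 and comes back at 8. It bypasses 6 and 7 and replaces the radical logic with a hydrazone-based reductive deoxygenation.
- 5 is condensed with TsNHNH2 (cat. TsOH, EtOH, reflux, 48 h) to give the tosylhydrazone F3.
- F3 is reduced at the C=N bond with catecholborane (CHCl3, 0 °C) and then heated with NaOAc·3H2O. This expels sulfinate and nitrogen and leaves the C5 methylene of 8.
- The nitrile tolerates catecholborane, and no C5 cation is formed.

**Risk C, step 1.** The pyridine may inhibit the Pd catalyst, or the palladium enolate may aromatise to 5-hydroxyquinoline by β-hydride loss.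
- The fallback sets out from 1 and comes back at 3. It reverses the polarity of the coupling.
- 1 is brominated (Br2, 33% HBr in AcOH, rt) to give 6-bromo-7,8-dihydroquinolin-5(6H)-one F4.
- Commercial 3,4-dimethoxyphenylmagnesium bromide is transmetalated with ZnBr2 (THF, 0 °C) to give (3,4-dimethoxyphenyl)zinc bromide F5.
- F4 and F5 are joined in a Negishi-type coupling of the α-bromo ketone (NiCl2(dme), 10 mol %, 4,4'-di-tert-butyl-2,2'-bipyridine, 12 mol %, THF/DME, −20 °C).
- This coupling runs through the α-keto radical under non-basic conditions and gives 3.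

Further compounds
F1 | step 2 | (±)-3-[6-(3,4-dimethoxyphenyl)-5-oxo-5,6,7,8-tetrahydroquinolin-6-yl]propanenitrile | COc1ccc(C2(CCC#N)CCc3ncccc3C2=O)cc1OC
F2 | step 2 | 3-[(6R)-6-(3,4-dimethoxyphenyl)-5-oxo-5,6,7,8-tetrahydroquinolin-6-yl]propanenitrile | COc1ccc([C@]2(CCC#N)CCc3ncccc3C2=O)cc1OC
F3 | step 4 | N'-[(6S)-6-(2-cyanoethyl)-6-(3,4-dimethoxyphenyl)-7,8-dihydroquinolin-5(6H)-ylidene]-4-methylbenzenesulfonohydrazide | COc1ccc([C@@]2(CCC#N)CCc3ncccc3C2=NNS(=O)(=O)c4ccc(C)cc4)cc1OC
F4 | step 1 | 6-bromo-7,8-dihydroquinolin-5(6H)-one | O=C1C(Br)CCc2ncccc12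
F5 | step 1 | (3,4-dimethoxyphenyl)zinc bromide | COc1ccc([Zn]Br)cc1OC
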